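A direct plan would chlorinate methyl 2-hydroxy-4-methoxy-6-pentylbenzoate A1 to its 3-chloro derivative A2, hydrolyse A2, acylate the 4-OH of tert-butyl 2,4-dihydroxy-6-pentylbenzoate A3 with the resulting acid to the tert-butyl ester A4 of the target and cleave A4 with acid. The chlorination of A1 would be weak, because the free 2-OH would direct the electrophile to C5 as readily as to C3, so that isomers would have to be separated. The esterification of A3 would be weak, because the acyl donor would be a 2,6-disubstituted salicylic acid, shielded at the carbonyl and prone to self-acylation. The hydrolysis of the hindered, chelated ester A2 would need forcing base.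

The route disconnects ring A itself instead of the depside C–O bond beside it. Ring B is acylated at O-4 with unhindered oct-2-ynoic acid, and the aryl ynoate then takes up a four-carbon vinylketene acetal that already carries chlorine on its C2, between a masked hydroxyl (C1) and the methoxy group (C3). One [4+2] cycloaddition–aromatisation forms C1–C2 and C5–C6 of ring A and places CO2Ar, OH, Cl, OMe, H and pentyl around it through the polarity of the two partners. No arene is chlorinated, no hindered methyl ester is hydrolysed, and no 2,6-disubstituted benzoic acid is esterified.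

Key step: step 5

Remark: the target has no stereocentre; the double-bond geometry of the enoate and of the diene and the single stereocentre of the cycloadduct are lost on aromatisation and are left uncontrolled.

Step 1
Reactants: 1 2,4-dihydroxy-6-pentylbenzoic acid (olivetolic acid)
Product: 2 benzyl 2,4-dihydroxy-6-pentylbenzoate
Conditions: BnBr (1.05 eq), KHCO3 (1.2 eq), DMF, rt
Reagents that add atoms: benzyl bromide, BrCc1ccccc1
Why: Carboxylate O-alkylation (SN2) – the weak base KHCO3 deprotonates only the carboxylic acid, so benzyl bromide should alkylate the carboxylate alone, and the mild conditions avoid decarboxylation of the β-resorcylic acid.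

Step 2
Reactants: 2 benzyl 2,4-dihydroxy-6-pentylbenzoate; 3 oct-2-ynoic acid
Product: 4 benzyl 2-hydroxy-4-(oct-2-ynoyloxy)-6-pentylbenzoate
Conditions: DCC (1.1 eq), DMAP (0.05 eq), CH2Cl2, 0 °C → rt
Reagents that add atoms: none
Why: Steglich esterification – the activated, unhindered ynoic acid should acylate the free 4-OH, while the 2-OH, hydrogen-bonded to the benzyl ester carbonyl, stays unreacted, and low temperature with little DMAP keeps conjugate addition to the ynoate in check.

Step 3
Reactants: 5 methyl 2-chloro-3-oxobutanoate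
Product: 7 methyl 2-chloro-3-methoxybut-2-enoate, via dimethyl ketal 6 (not isolated)
Conditions: HC(OMe)3 (1.5 eq), conc. H2SO4 (cat.), rt; then KHSO4 (cat.), distil off HCO2Me/MeOH (bath 140 °C); vacuum distillation
Reagents that add atoms: trimethyl orthoformate, COC(OC)OC
Why: Acid-catalysed orthoester ketalisation followed by elimination of methanol (enol ether formation) – the ketal should lose MeOH toward the conjugated β-methoxy enoate, with the chlorine fixed at C2 by the starting material.

Step 4
Reactants: 7 methyl 2-chloro-3-methoxybut-2-enoate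
Product: 9 2-chloro-1,3-dimethoxy-1-(trimethylsilyloxy)buta-1,3-diene, via lithium dienolate 8 (not isolated)
Conditions: LiN(i-Pr)2 (LDA, 1.1 eq), THF, –78 °C; Me3SiCl (1.3 eq), –78 °C → rt; pentane, filter, Kugelrohr distillation
Reagents that add atoms: chlorotrimethylsilane, C[Si](C)(C)Cl
Why: γ-Deprotonation of a vinylogous ester and O-silylation of the extended enolate (vinylketene silyl acetal synthesis) – the C4 methyl group holds the only acidic C–H, and the hard silyl chloride should trap the dienolate on oxygen at low temperature before the α-chloro enolate can decompose.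

Step 5
Reactants: 4 benzyl 2-hydroxy-4-(oct-2-ynoyloxy)-6-pentylbenzoate; 9 2-chloro-1,3-dimethoxy-1-(trimethylsilyloxy)buta-1,3-diene
Product: 12 benzyl 4-[(3-chloro-2-hydroxy-4-methoxy-6-pentylbenzoyl)oxy]-2-hydroxy-6-pentylbenzoate, via trimethylsilyl ether 10 (not isolated), via cyclohexadiene cycloadduct 11 (not isolated)
Conditions: (a) MeC(OSiMe3)=NSiMe3 (BSA, 1.2 eq), PhMe, 60 °C; (b) 9 (3 eq), PhMe, 120 °C, sealed tube; (c) 1 M HCl, THF, rt
Reagents that add atoms: none
Why: Thermal, strongly polarised [4+2] cycloaddition (Diels–Alder benzannulation) followed by aromatisation: the 1,1-dioxygenated terminus and the 3-methoxy group of vinylketene acetal 9 both raise the HOMO coefficient at its CH2 carbon, which should bond to the pentyl-bearing β-carbon of ynoate 10 while the ketene acetal carbon bonds to the α-carbon, so that cyclohexa-1,4-diene 11 carries pentyl and the masked hydroxyl on either side of the ester carbon. The closest known reaction type is the resorcylate synthesis from 2-alkynoates and 1,1-dialkoxy- or 1-alkoxy-1-silyloxy-3-oxybuta-1,3-dienes, here with chlorine on C2 of the diene and an aryl in place of an alkyl ester. Ring A is closed intermolecularly in [4+2] mode, the new bonds being C1–C2 and C5–C6 of the later benzoyl ring; the acidic work-up should ionise the mixed silyl methyl ketal of 11 with loss of the more basic methoxy group, the ring CH2 then loses a proton to aromatise, and the O–SiMe3 bonds are hydrolysed. No stereocentre remains, since the single stereocentre of 11 and the double-bond geometry of 9 vanish on aromatisation. The step needs regioselectivity, secured by the matched polarity of diene and ynoate, and chemoselectivity, secured by neutral thermal conditions (benzyl and aryl esters inert) and by the prior O-silylation of the chelated 2-OH with BSA, which keeps this phenol from protonating the ketene acetal. Because chlorine sits on C2 of the diene between the two oxygen-bearing carbons, it can only end at C3 of ring A.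

Step 6
Reactants: 12 benzyl 4-[(3-chloro-2-hydroxy-4-methoxy-6-pentylbenzoyl)oxy]-2-hydroxy-6-pentylbenzoate
Product: 13 4-[(3-chloro-2-hydroxy-4-methoxy-6-pentylbenzoyl)oxy]-2-hydroxy-6-pentylbenzoic acid (CNP0310773.0)
Conditions: H2 (1 atm), Pd/C (10 wt%), EtOAc, rt, stopped after uptake of one equivalent
Reagents that add atoms: none
Why: Hydrogenolysis of a benzyl ester – the benzylic C–O bond should be cleaved under neutral conditions in which the depside ester, the methyl ether and the electron-rich aryl chloride (no base present) persist.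

## Compound list
1 | 2,4-dihydroxy-6-pentylbenzoic acid (olivetolic acid) | CCCCCc1cc(O)cc(O)c1C(=O)O | starting material
2 | benzyl 2,4-dihydroxy-6-pentylbenzoate | CCCCCc1cc(O)cc(O)c1C(=O)OCc1ccccc1 | intermediate
3 | oct-2-ynoic acid | CCCCCC#CC(=O)O | starting material
4 | benzyl 2-hydroxy-4-(oct-2-ynoyloxy)-6-pentylbenzoate | CCCCCC#CC(=O)Oc1cc(CCCCC)c(C(=O)OCc2ccccc2)c(O)c1 | intermediate
5 | methyl 2-chloro-3-oxobutanoate (racemic) | CC(=O)C(Cl)C(=O)OC | starting material
6 | methyl 2-chloro-3,3-dimethoxybutanoate (racemic, not isolated) | CC(OC)(OC)C(Cl)C(=O)OC | intermediate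
7 | methyl 2-chloro-3-methoxybut-2-enoate (E/Z mixture) | COC(C)=C(Cl)C(=O)OC | intermediate
8 | lithium 2-chloro-1,3-dimethoxybuta-1,3-dien-1-olate (not isolated) | C=C(OC)C(Cl)=C(OC)O[Li] | intermediate
9 | 2-chloro-1,3-dimethoxy-1-(trimethylsilyloxy)buta-1,3-diene (E/Z mixture at C1=C2) | C=C(OC)C(Cl)=C(OC)O[Si](C)(C)C | intermediate
10 | benzyl 4-(oct-2-ynoyloxy)-6-pentyl-2-(trimethylsilyloxy)benzoate (not isolated) | CCCCCC#CC(=O)Oc1cc(CCCCC)c(C(=O)OCc2ccccc2)c(O[Si](C)(C)C)c1 | intermediate
11 | benzyl 4-{[5-chloro-4,6-dimethoxy-2-pentyl-6-(trimethylsilyloxy)cyclohexa-1,4-diene-1-carbonyl]oxy}-6-pentyl-2-(trimethylsilyloxy)benzoate (racemic, not isolated) | CCCCCC1=C(C(=O)Oc2cc(CCCCC)c(C(=O)OCc3ccccc3)c(O[Si](C)(C)C)c2)C(OC)(O[Si](C)(C)C)C(Cl)=C(OC)C1 | intermediate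
12 | benzyl 4-[(3-chloro-2-hydroxy-4-methoxy-6-pentylbenzoyl)oxy]-2-hydroxy-6-pentylbenzoate | CCCCCc1cc(OC(=O)c2c(CCCCC)cc(OC)c(Cl)c2O)cc(O)c1C(=O)OCc1ccccc1 | intermediate
13 | 4-[(3-chloro-2-hydroxy-4-methoxy-6-pentylbenzoyl)oxy]-2-hydroxy-6-pentylbenzoic acid (CNP0310773.0) | CCCCCc1cc(OC(=O)c2c(CCCCC)cc(OC)c(Cl)c2O)cc(O)c1C(=O)O | target

Total step count: 6. Longest linear sequence: 4 steps (1 → 2 → 4 → 12 → 13, or 5 → 7 → 9 → 12 → 13).

Steps most likely to fail:

Step 5. The cycloaddition may stall, because chlorine lowers the nucleophilicity of the diene and the internal ynoate is only a moderate dienophile. On prolonged heating, decomposition of the diene or [2+2] addition at its ketene acetal bond could take over. The fallback closes ring A on a more electrophilic dienophile away from ring B and makes the depside bond afterwards; it sets out from 9 and comes back at 12. Diene 9 and oct-2-ynal F1 (PhMe, 60 °C) would give the cycloadduct 5-chloro-4,6-dimethoxy-2-pentyl-6-(trimethylsilyloxy)cyclohexa-1,4-diene-1-carbaldehyde F2 (not isolated). Dilute HCl would turn it into 3-chloro-2-hydroxy-4-methoxy-6-pentylbenzaldehyde F3. Pinnick oxidation (NaClO2, NaH2PO4, 2-methyl-2-butene, t-BuOH/H2O) would give 3-chloro-2-hydroxy-4-methoxy-6-pentylbenzoic acid F4. The mixed-anhydride depside esterification ((CF3CO)2O, PhMe, rt) would join F4 to the 4-OH of 2 to give 12.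

Step 4. The lithium dienolate may lose chloride, condense with unreacted enoate or be silylated on carbon before O-silylation. The fallback uses no lithium base and separates O-methylation from ring formation; it sets out from 5 (with 4, silylated to 10 as in step 5) and comes back at 12. Double silylation of 5 with Me3SiOTf/Et3N (Et2O, 0 °C) would give 2-chloro-1-methoxy-1,3-bis(trimethylsilyloxy)buta-1,3-diene F5. Under the conditions of step 5 this more electron-rich diene would add to 10 to give the cycloadduct benzyl 4-{[5-chloro-6-methoxy-2-pentyl-4,6-bis(trimethylsilyloxy)cyclohexa-1,4-diene-1-carbonyl]oxy}-6-pentyl-2-(trimethylsilyloxy)benzoate F6 (not isolated). Acidic work-up would give benzyl 4-[(3-chloro-2,4-dihydroxy-6-pentylbenzoyl)oxy]-2-hydroxy-6-pentylbenzoate F7. Me3SiCHN2 in PhMe/MeOH would methylate only its non-chelated 4-OH, since both 2-OH groups are hydrogen-bonded to ester carbonyls, to give 12.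

Step 3. The ketal may resist loss of methanol, or the α-chlorine may be lost during the acidic distillation. The fallback reverses the order of events: the enol ether is bought and then chlorinated. It bypasses 5, sets out from commercial methyl (E)-3-methoxybut-2-enoate F8 and comes back at 7. F8 would be chlorinated at C2 with N-chlorosuccinimide in MeCN (electrophilic substitution at the nucleophilic carbon of the enol ether) to give 7. Any deconjugated isomer would converge on the same dienolate in step 4.

Further compounds
F1 | step 5 | oct-2-ynal | CCCCCC#CC=O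
F2 | step 5 | 5-chloro-4,6-dimethoxy-2-pentyl-6-(trimethylsilyloxy)cyclohexa-1,4-diene-1-carbaldehyde (racemic) | CCCCCC1=C(C=O)C(OC)(O[Si](C)(C)C)C(Cl)=C(OC)C1
F3 | step 5 | 3-chloro-2-hydroxy-4-methoxy-6-pentylbenzaldehyde | CCCCCc1cc(OC)c(Cl)c(O)c1C=O
F4 | step 5 | 3-chloro-2-hydroxy-4-methoxy-6-pentylbenzoic acid | CCCCCc1cc(OC)c(Cl)c(O)c1C(=O)O
F5 | step 4 | 2-chloro-1-methoxy-1,3-bis(trimethylsilyloxy)buta-1,3-diene | C=C(O[Si](C)(C)C)C(Cl)=C(OC)O[Si](C)(C)C
F6 | step 4 | benzyl 4-{[5-chloro-6-methoxy-2-pentyl-4,6-bis(trimethylsilyloxy)cyclohexa-1,4-diene-1-carbonyl]oxy}-6-pentyl-2-(trimethylsilyloxy)benzoate (racemic) | CCCCCC1=C(C(=O)Oc2cc(CCCCC)c(C(=O)OCc3ccccc3)c(O[Si](C)(C)C)c2)C(OC)(O[Si](C)(C)C)C(Cl)=C(O[Si](C)(C)C)C1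
F7 | step 4 | benzyl 4-[(3-chloro-2,4-dihydroxy-6-pentylbenzoyl)oxy]-2-hydroxy-6-pentylbenzoate | CCCCCc1cc(OC(=O)c2c(CCCCC)cc(O)c(Cl)c2O)cc(O)c1C(=O)OCc1ccccc1
F8 | step 3 | methyl (E)-3-methoxybut-2-enoate | CO/C(C)=C/C(=O)OC
A1 | direct plan | methyl 2-hydroxy-4-methoxy-6-pentylbenzoate | CCCCCc1cc(OC)cc(O)c1C(=O)OC
A2 | direct plan | methyl 3-chloro-2-hydroxy-4-methoxy-6-pentylbenzoate | CCCCCc1cc(OC)c(Cl)c(O)c1C(=O)OC
A3 | direct plan | tert-butyl 2,4-dihydroxy-6-pentylbenzoate | CCCCCc1cc(O)cc(O)c1C(=O)OC(C)(C)C
A4 | direct plan | tert-butyl 4-[(3-chloro-2-hydroxy-4-methoxy-6-pentylbenzoyl)oxy]-2-hydroxy-6-pentylbenzoate | CCCCCc1cc(OC(=O)c2c(CCCCC)cc(OC)c(Cl)c2O)cc(O)c1C(=O)OC(C)(C)C
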